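**Retrosynthetic overview**
1. Target ⇐ desilylation ⇐ silylated oxolane ⇐ Lewis-acid ring expansion of a (3-acetoxyalkyl)oxirane: the C6–C7 oxirane becomes the oxolane while the acetate moves from O4 to O6 (sets C6 and C7; the only ring-forming event).
2. That oxirane acetate ⇐ acetylation and OH-directed epoxidation of an (E)-homoallylic bromohydrin ⇐ bromide opening of a (3R,4R)-alkynyl oxirane (sets C3–Br).
3. C5–C6 disconnection: epoxy triflate from the Sharpless epoxide of (E)-5-silylpent-2-en-4-yn-1-ol plus the (E)-vinyllithium of the C6–C15 fragment.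
4. C6–C15 fragment ⇐ hydrozirconation–iodination ⇐ anti-bromohydrin from enamine α-bromination of (E)-hept-4-enal and propargylation (sets C9, C10).
5. Ring order: C3–C4 oxirane (made first, opened by bromide) → C6–C7 oxirane (made late) → oxolane.

Assumption: (2E)-pent-2-en-4-yn-1-ol and (4E)-hept-4-enal are bought as pure E isomers; locants C1–C15 follow the target chain (C1 = alkyne CH, ring oxygen on C4 and C7).
Assumption: the ligand in step 8 is used as the enantiomer matched with syn delivery from the C4 hydroxyl; a test run shows which one that is.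

Step 1
Reactants: 1 (2E)-pent-2-en-4-yn-1-ol
Product: 3 (2E)-5-(trimethylsilyl)pent-2-en-4-yn-1-ol, via bis-silyl ether 2 (not isolated)
Conditions: EtMgBr (2.2 equiv), THF, 0 °C to rt; TMSCl (2.3 equiv); then 1 M HCl, 0 °C
Reagents that add atoms: chlorotrimethylsilane, C[Si](C)(C)Cl
Why: Double deprotonation and silylation followed by selective hydrolysis of the labile O–Si bond (C-silylation of a terminal alkyne) masks the acidic alkyne C–H for the later organolithium coupling; no stereocentre is formed.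

Step 2
Reactants: 3 (2E)-5-(trimethylsilyl)pent-2-en-4-yn-1-ol
Product: 4 {(2R,3R)-3-[(trimethylsilyl)ethynyl]oxiran-2-yl}methanol
Conditions: Ti(OiPr)4 (10 mol %), D-(−)-diethyl tartrate (12 mol %), t-BuOOH, 4 Å molecular sieves, CH2Cl2, −20 °C
Reagents that add atoms: tert-butyl hydroperoxide, CC(C)(C)OO
Why: Sharpless asymmetric epoxidation of the (E)-allylic alcohol; the D-(−)-tartrate delivers oxygen to the face that gives the (2R,3R)-oxirane (C4 and C3 of the target chain).

Step 3
Reactants: 5 (4E)-hept-4-enal; 6 3-bromoprop-1-yne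
Product: 9 (4S,5R,7E)-5-bromodec-7-en-1-yn-4-ol, via bromoaldehyde 7 (not isolated), via allenylzinc bromide 8 (not isolated)
Conditions: (R)-2-{bis[3,5-bis(trifluoromethyl)phenyl](trimethylsilyloxy)methyl}pyrrolidine (10 mol %), NBS, CH2Cl2, −40 °C; then Zn dust, 6, THF, −20 °C; aq NH4Cl
Reagents that add atoms: N-bromosuccinimide, O=C1CCC(=O)N1Br
Why: Enamine-catalysed α-bromination sets C10 (R) under catalyst control, and zinc-mediated Barbier propargylation of the un-isolated aldehyde follows the Cornforth (polar Felkin–Anh) model to give the 9,10-anti bromohydrin (9S).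

Step 4
Reactants: 9 (4S,5R,7E)-5-bromodec-7-en-1-yn-4-ol
Product: 10 tert-butyl{[(4S,5R,7E)-5-bromodec-7-en-1-yn-4-yl]oxy}dimethylsilane
Conditions: TBSOTf, 2,6-lutidine, CH2Cl2, −78 °C
Reagents that add atoms: tert-butyldimethylsilyl triflate, CC(C)(C)[Si](C)(C)OS(=O)(=O)C(F)(F)F
Why: Low-temperature, non-nucleophilic silylation protects O9 without closing the bromohydrin to an epoxide, and later keeps O9 from directing the epoxidation or entering the ring-forming step.

Step 5
Reactants: 10 tert-butyl{[(4S,5R,7E)-5-bromodec-7-en-1-yn-4-yl]oxy}dimethylsilane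
Product: 12 tert-butyl{[(1E,4S,5R,7E)-5-bromo-1-iododeca-1,7-dien-4-yl]oxy}dimethylsilane, via alkenylzirconocene 11 (not isolated)
Conditions: Cp2Zr(H)Cl (1.3 equiv), THF, rt; then I2, 0 °C
Reagents that add atoms: iodine, II
Why: syn-Hydrozirconation of the terminal alkyne puts zirconium on C6 and iodinolysis with retention gives the (E)-vinyl iodide (hydrozirconation–iodination); the internal alkene and the alkyl bromide react far more slowly.

Step 6
Reactants: 12 tert-butyl{[(1E,4S,5R,7E)-5-bromo-1-iododeca-1,7-dien-4-yl]oxy}dimethylsilane; 4 {(2R,3R)-3-[(trimethylsilyl)ethynyl]oxiran-2-yl}methanol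
Product: 15 (3R,4R,6E,9S,10R,12E)-10-bromo-9-(tert-butyldimethylsilyloxy)-3,4-epoxy-1-(trimethylsilyl)pentadeca-6,12-dien-1-yne, via epoxy triflate 13 (not isolated), via vinyllithium 14 (not isolated)
Conditions: 4: Tf2O, 2,6-lutidine, CH2Cl2, −78 °C, cold filtration; 12: t-BuLi (2.0 equiv), Et2O, −78 °C; combine, −78 to −40 °C
Reagents that add atoms: none
Why: Iodine–lithium exchange keeps the E geometry and the vinyllithium displaces the primary triflate (SN2 alkylation of an organolithium) faster than it opens the oxirane or attacks silicon, so the C5–C6 bond forms without touching a stereocentre.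

Step 7
Reactants: 15 (3R,4R,6E,9S,10R,12E)-10-bromo-9-(tert-butyldimethylsilyloxy)-3,4-epoxy-1-(trimethylsilyl)pentadeca-6,12-dien-1-yne
Product: 16 (3S,4R,6E,9S,10R,12E)-3,10-dibromo-9-(tert-butyldimethylsilyloxy)-1-(trimethylsilyl)pentadeca-6,12-dien-1-yn-4-ol
Conditions: MgBr2·OEt2 (3 equiv), Et2O, −20 to 0 °C
Reagents that add atoms: magnesium dibromide, [Mg+2].[Br-].[Br-]
Why: Lewis-acid-assisted SN2 opening of the alkynyl oxirane by bromide at the activated propargylic carbon inverts C3 (3R to 3S), gives the anti bromohydrin and frees the C4 hydroxyl.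

Step 8
Reactants: 16 (3S,4R,6E,9S,10R,12E)-3,10-dibromo-9-(tert-butyldimethylsilyloxy)-1-(trimethylsilyl)pentadeca-6,12-dien-1-yn-4-ol
Product: 17 (3S,4R,6S,7S,9S,10R,12E)-3,10-dibromo-9-(tert-butyldimethylsilyloxy)-6,7-epoxy-1-(trimethylsilyl)pentadec-12-en-1-yn-4-ol
Conditions: VO(OiPr)3 (2 mol %), trans-N,N'-dihydroxy-N,N'-bis(diphenylacetyl)cyclohexane-1,2-diamine (3 mol %, the matched enantiomer), cumene hydroperoxide, toluene, 0 °C
Reagents that add atoms: cumene hydroperoxide, CC(C)(OO)c1ccccc1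
Why: Hydroxyl-directed vanadium-catalysed epoxidation of the homoallylic alcohol delivers oxygen to C6=C7 from the face 1,3-syn to the C4 hydroxyl (6S,7S; trans from the E alkene), the chiral ligand reinforcing the weak intrinsic bias, while the undirected C12=C13 alkene stays intact.

Step 9
Reactants: 17 (3S,4R,6S,7S,9S,10R,12E)-3,10-dibromo-9-(tert-butyldimethylsilyloxy)-6,7-epoxy-1-(trimethylsilyl)pentadec-12-en-1-yn-4-ol
Product: 18 (3S,4R,6S,7S,9S,10R,12E)-3,10-dibromo-9-(tert-butyldimethylsilyloxy)-6,7-epoxy-1-(trimethylsilyl)pentadec-12-en-1-yn-4-yl acetate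
Conditions: Ac2O, pyridine, DMAP (cat.), CH2Cl2, 0 °C
Reagents that add atoms: acetic anhydride, CC(=O)OC(C)=O
Why: DMAP-catalysed acetylation of the only free hydroxyl is faster than base-induced closure of the bromohydrin and places the acyl group 1,3 to the oxirane for the next step; no stereocentre changes.

Step 10
Reactants: 18 (3S,4R,6S,7S,9S,10R,12E)-3,10-dibromo-9-(tert-butyldimethylsilyloxy)-6,7-epoxy-1-(trimethylsilyl)pentadec-12-en-1-yn-4-yl acetate
Product: 20 (2R,3R,5R)-5-[(1S)-1-bromo-3-(trimethylsilyl)prop-2-yn-1-yl]-2-[(2S,3R,5E)-3-bromo-2-(tert-butyldimethylsilyloxy)oct-5-en-1-yl]oxolan-3-yl acetate, via bicyclic ortho ester 19 (not isolated)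
Conditions: BF3·OEt2 (0.2 equiv), CH2Cl2, −40 to 0 °C
Reagents that add atoms: none
Why: Proposed new method: BF3 activates the oxirane, the C4 acetate carbonyl opens it at C6 in a 6-exo mode with inversion (6S to 6R) to a six-membered acyloxonium ion that the C7 alkoxide caps as the 2,7,8-trioxabicyclo[3.2.1]octane ortho ester 19 (closest known reaction: the Lewis-acid rearrangement of 3,4-epoxyalkyl esters to bicyclic ortho esters), and the new part is that the Lewis acid re-ionises 19 to the five-membered acyloxonium ion so that the released O4 displaces O7 at C7 with inversion (7S to 7R) in a 5-exo SN2, the only irreversible exit, which enlarges the three-membered ether to the oxolane and leaves the acetate on O6 (related known behaviour: acyloxonium-mediated anhydro-ring formation in polyol acetates).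

Step 11
Reactants: 20 (2R,3R,5R)-5-[(1S)-1-bromo-3-(trimethylsilyl)prop-2-yn-1-yl]-2-[(2S,3R,5E)-3-bromo-2-(tert-butyldimethylsilyloxy)oct-5-en-1-yl]oxolan-3-yl acetate
Product: 21 (2R,3R,5R)-2-[(2S,3R,5E)-3-bromo-2-hydroxyoct-5-en-1-yl]-5-[(1S)-1-bromoprop-2-yn-1-yl]oxolan-3-yl acetate
Conditions: TBAF, AcOH (1:1, 3 equiv), THF, 0 °C to rt
Reagents that add atoms: none
Why: Buffered fluoride cleaves both the O–Si bond at C9 and the C(sp)–Si bond without generating a free alkoxide beside C10–Br (no epoxide closure, no acetate loss), so no stereocentre is affected.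

**Compound list**
1 | (2E)-pent-2-en-4-yn-1-ol | C#C/C=C/CO | starting material
2 | trimethyl{[(2E)-5-(trimethylsilyl)pent-2-en-4-yn-1-yl]oxy}silane | C[Si](C)(C)C#C/C=C/CO[Si](C)(C)C | intermediate
3 | (2E)-5-(trimethylsilyl)pent-2-en-4-yn-1-ol | C[Si](C)(C)C#C/C=C/CO | intermediate
4 | {(2R,3R)-3-[(trimethylsilyl)ethynyl]oxiran-2-yl}methanol | C[Si](C)(C)C#C[C@H]1O[C@@H]1CO | intermediate
5 | (4E)-hept-4-enal | CC/C=C/CCC=O | starting material
6 | 3-bromoprop-1-yne (propargyl bromide) | C#CCBr | starting material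
7 | (2R,4E)-2-bromohept-4-enal | O=C[C@H](Br)C/C=C/CC | intermediate
8 | bromo(propa-1,2-dien-1-yl)zinc | C=C=C[Zn]Br | intermediate
9 | (4S,5R,7E)-5-bromodec-7-en-1-yn-4-ol | C#CC[C@H](O)[C@H](Br)C/C=C/CC | intermediate
10 | tert-butyl{[(4S,5R,7E)-5-bromodec-7-en-1-yn-4-yl]oxy}dimethylsilane | C#CC[C@H](O[Si](C)(C)C(C)(C)C)[C@H](Br)C/C=C/CC | intermediate
11 | chlorobis(cyclopentadienyl)[(1E,4S,5R,7E)-5-bromo-4-(tert-butyldimethylsilyloxy)deca-1,7-dien-1-yl]zirconium | Cl[Zr](/C=C/C[C@H](O[Si](C)(C)C(C)(C)C)[C@H](Br)C/C=C/CC)(C1C=CC=C1)C1C=CC=C1 | intermediate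
12 | tert-butyl{[(1E,4S,5R,7E)-5-bromo-1-iododeca-1,7-dien-4-yl]oxy}dimethylsilane | I/C=C/C[C@H](O[Si](C)(C)C(C)(C)C)[C@H](Br)C/C=C/CC | intermediate
13 | {(2R,3R)-3-[(trimethylsilyl)ethynyl]oxiran-2-yl}methyl trifluoromethanesulfonate | C[Si](C)(C)C#C[C@H]1O[C@@H]1COS(=O)(=O)C(F)(F)F | intermediate
14 | [(1E,4S,5R,7E)-5-bromo-4-(tert-butyldimethylsilyloxy)deca-1,7-dien-1-yl]lithium | [Li]/C=C/C[C@H](O[Si](C)(C)C(C)(C)C)[C@H](Br)C/C=C/CC | intermediate
15 | (3R,4R,6E,9S,10R,12E)-10-bromo-9-(tert-butyldimethylsilyloxy)-3,4-epoxy-1-(trimethylsilyl)pentadeca-6,12-dien-1-yne | C[Si](C)(C)C#C[C@H]1O[C@@H]1C/C=C/C[C@H](O[Si](C)(C)C(C)(C)C)[C@H](Br)C/C=C/CC | intermediate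
16 | (3S,4R,6E,9S,10R,12E)-3,10-dibromo-9-(tert-butyldimethylsilyloxy)-1-(trimethylsilyl)pentadeca-6,12-dien-1-yn-4-ol | C[Si](C)(C)C#C[C@H](Br)[C@H](O)C/C=C/C[C@H](O[Si](C)(C)C(C)(C)C)[C@H](Br)C/C=C/CC | intermediate
17 | (3S,4R,6S,7S,9S,10R,12E)-3,10-dibromo-9-(tert-butyldimethylsilyloxy)-6,7-epoxy-1-(trimethylsilyl)pentadec-12-en-1-yn-4-ol | C[Si](C)(C)C#C[C@H](Br)[C@H](O)C[C@@H]1O[C@H]1C[C@H](O[Si](C)(C)C(C)(C)C)[C@H](Br)C/C=C/CC | intermediate
18 | 4-O-acetate of 17 | C[Si](C)(C)C#C[C@H](Br)[C@H](OC(C)=O)C[C@@H]1O[C@H]1C[C@H](O[Si](C)(C)C(C)(C)C)[C@H](Br)C/C=C/CC | intermediate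
19 | 1-methyl-2,7,8-trioxabicyclo[3.2.1]octane ortho ester whose ortho carbon is bonded to O4, O6 and O7 (C3 S, C4 R, C6 R, C7 S, C9 S, C10 R) | C[C@@]12O[C@@H]([C@@H](Br)C#C[Si](C)(C)C)C[C@@H](O1)[C@H](C[C@H](O[Si](C)(C)C(C)(C)C)[C@H](Br)C/C=C/CC)O2 | intermediate
20 | (2R,3R,5R)-5-[(1S)-1-bromo-3-(trimethylsilyl)prop-2-yn-1-yl]-2-[(2S,3R,5E)-3-bromo-2-(tert-butyldimethylsilyloxy)oct-5-en-1-yl]oxolan-3-yl acetate | C[Si](C)(C)C#C[C@H](Br)[C@H]1C[C@@H](OC(C)=O)[C@@H](C[C@H](O[Si](C)(C)C(C)(C)C)[C@H](Br)C/C=C/CC)O1 | intermediate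
21 | (2R,3R,5R)-2-[(2S,3R,5E)-3-bromo-2-hydroxyoct-5-en-1-yl]-5-[(1S)-1-bromoprop-2-yn-1-yl]oxolan-3-yl acetate | C#C[C@H](Br)[C@H]1C[C@@H](OC(C)=O)[C@@H](C[C@H](O)[C@H](Br)C/C=C/CC)O1 | target

**Step count and risks**

Total steps: 11. Longest linear sequence: 9 (steps 3 to 11, from 5).

Steps most likely to fail:

Step 3 (bromoaldehyde 7 racemises easily and the addition is only substrate-controlled). The fallback sets out from 5 and comes back at 7. The same enamine bromination is quenched with NaBH4 in MeOH to give (2R,4E)-2-bromohept-4-en-1-ol F1, a stable compound that can be purified and whose enantiomeric purity can be measured. Dess–Martin periodinane (NaHCO3, CH2Cl2, 0 °C) then returns aldehyde 7 immediately before the zinc-mediated addition, so the one-pot protocol is replaced by a stepwise one through an isolable alcohol.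

Step 6 (vinyllithium generated beside a secondary bromide; a sensitive triflate as electrophile). The fallback sets out from 10 and 4 and comes back at 15. The bond is made at the alkyne oxidation level: n-BuLi converts 10 into lithium acetylide F2, which is alkylated by triflate 13 (THF/DMPU, −78 °C) to skipped diyne F3. trans-Selective semihydrogenation of the internal dialkyl alkyne with Cp*Ru(cod)Cl and H2 (the silyl-capped alkyne is shielded) then gives 15.

Step 10 (the proposed ring expansion; it may stop at ortho ester 19 or be diverted by adventitious water). The fallback sets out from 17, uses only known chemistry and comes back at 20. Camphorsulfonic acid in CH2Cl2 triggers the established 5-endo opening of the 3,4-epoxy alcohol by O4 at C7 with inversion, giving (2R,3S,5R)-5-[(1S)-1-bromo-3-(trimethylsilyl)prop-2-yn-1-yl]-2-[(2S,3R,5E)-3-bromo-2-(tert-butyldimethylsilyloxy)oct-5-en-1-yl]oxolan-3-ol F4, whose hydroxyl is trans to the C7 side chain. A Mitsunobu reaction with acetic acid (PPh3, DIAD, toluene) inverts C6 and installs the acetate to give 20.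

Further compounds
F1 | step 3 | (2R,4E)-2-bromohept-4-en-1-ol | OC[C@H](Br)C/C=C/CC
F2 | step 6 | [(4S,5R,7E)-5-bromo-4-(tert-butyldimethylsilyloxy)dec-7-en-1-yn-1-yl]lithium | [Li]C#CC[C@H](O[Si](C)(C)C(C)(C)C)[C@H](Br)C/C=C/CC
F3 | step 6 | (3R,4R,9S,10R,12E)-10-bromo-9-(tert-butyldimethylsilyloxy)-3,4-epoxy-1-(trimethylsilyl)pentadec-12-ene-1,6-diyne | C[Si](C)(C)C#C[C@H]1O[C@@H]1CC#CC[C@H](O[Si](C)(C)C(C)(C)C)[C@H](Br)C/C=C/CC
F4 | step 10 | (2R,3S,5R)-5-[(1S)-1-bromo-3-(trimethylsilyl)prop-2-yn-1-yl]-2-[(2S,3R,5E)-3-bromo-2-(tert-butyldimethylsilyloxy)oct-5-en-1-yl]oxolan-3-ol | C[Si](C)(C)C#C[C@H](Br)[C@H]1C[C@H](O)[C@@H](C[C@H](O[Si](C)(C)C(C)(C)C)[C@H](Br)C/C=C/CC)O1
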